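With ring carbons C1 (isopropylidene-bearing), C2, C3, C4 (CHMe), C5 (quaternary) and C6 (chain-bearing CH), C7 as the indolylmethyl carbon and C8–C10 as the acid chain, the route exploits the 1,5-relationship of C1 and carboxyl C10 across C6–C8–C9 within the cyclohexane. A 6-alkyl dioxinone (C10 carbonyl, C9=C1) carrying the C4/C5 stereodiad, a silyl-protected C7 and a C6=C8 vinyl group is irradiated: intramolecular [2+2] forms C1–C6, closing the six-membered ring, and C8–C9; methanolysis then cleaves C1–C9 by retro-aldol reaction, delivering the C1 ketone, the C10 ester and the C6 stereocentre in one operation. An Ireland–Claisen rearrangement supplies the diad; isopropylidenation and indole attachment finish.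

Key step: step 8

Remark: the (R,R)-enantiomer of the diazaborolidine controller in step 4 is assumed to deliver the (2S,3S)-acid 8; should the sense of induction prove opposite, the equally available (S,S)-controller is used with no other change.

Step 1
Reactants: 1 1-{[tert-butyl(dimethyl)silyl]oxy}propan-2-one; 2 triethyl phosphonoacetate
Product: 3 ethyl (2E)-4-{[tert-butyl(dimethyl)silyl]oxy}-3-methylbut-2-enoate
Conditions: NaH, THF, 0 °C → rt; minor (Z)-isomer removed by chromatography
Reagents that add atoms: none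
Why: Horner–Wadsworth–Emmons olefination of the ketone by the stabilised phosphonate anion should place the ester trans to the larger CH2OTBS group, the (E)-geometry that the Claisen step needs.

Step 2
Reactants: 3 ethyl (2E)-4-{[tert-butyl(dimethyl)silyl]oxy}-3-methylbut-2-enoate
Product: 4 (2E)-4-{[tert-butyl(dimethyl)silyl]oxy}-3-methylbut-2-en-1-ol
Conditions: i-Bu2AlH (2.2 equiv), CH2Cl2, −78 → 0 °C; Rochelle salt work-up
Reagents that add atoms: none
Why: 1,2-Reduction of the enoate by the aluminium hydride should stop at the allylic alcohol and leave the silyl ether and the alkene geometry untouched.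

Step 3
Reactants: 4 (2E)-4-{[tert-butyl(dimethyl)silyl]oxy}-3-methylbut-2-en-1-ol; 5 propanoyl chloride
Product: 6 (2E)-4-{[tert-butyl(dimethyl)silyl]oxy}-3-methylbut-2-en-1-yl propanoate
Conditions: Et3N, DMAP (cat.), CH2Cl2, 0 °C
Reagents that add atoms: none
Why: Acylation of an unhindered primary allylic alcohol under nucleophilic catalysis is routine and does not disturb the alkene.

Step 4
Reactants: 6 (2E)-4-{[tert-butyl(dimethyl)silyl]oxy}-3-methylbut-2-en-1-yl propanoate
Product: 8 (2S,3S)-3-({[tert-butyl(dimethyl)silyl]oxy}methyl)-2,3-dimethylpent-4-enoic acid, via boron enolate 7 (not isolated)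
Conditions: (4R,5R)-2-bromo-1,3-bis{[3,5-bis(trifluoromethyl)phenyl]sulfonyl}-4,5-diphenyl-1,3,2-diazaborolidine (1.2 equiv), Et3N, toluene/hexane, −78 °C, then −20 → 4 °C; H2O work-up
Reagents that add atoms: none
Why: Enantioselective Ireland–Claisen rearrangement of a chiral boron ketene acetal: Et3N in the non-polar medium should give the E(O)-enolate 7 (methyl trans to O–B), whose chair transition state with the (E)-alkene sets the C4/C5 relationship (C4 methyl anti to CH2OTBS along the zigzag chain), while the C2-symmetric bis-sulfonamide on boron selects the enolate face and so the absolute configuration.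

Step 5
Reactants: 8 (2S,3S)-3-({[tert-butyl(dimethyl)silyl]oxy}methyl)-2,3-dimethylpent-4-enoic acid
Product: 9 (2S,3S)-3-({[tert-butyl(dimethyl)silyl]oxy}methyl)-2,3-dimethylpent-4-en-1-ol
Conditions: LiAlH4, Et2O, 0 °C → rt
Reagents that add atoms: none
Why: Hydride reduction of the carboxylic acid gives the primary alcohol; the α-centre is not epimerised because the acid reacts as its carboxylate, and the silyl ether and vinyl group are inert.

Step 6
Reactants: 9 (2S,3S)-3-({[tert-butyl(dimethyl)silyl]oxy}methyl)-2,3-dimethylpent-4-en-1-ol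
Product: 10 tert-butyl{[(2S,3S)-2-ethenyl-4-iodo-2,3-dimethylbutyl]oxy}dimethylsilane
Conditions: I2, PPh3, imidazole, CH2Cl2, 0 °C → rt
Reagents that add atoms: iodine, II
Why: Appel-type iodination through the alkoxyphosphonium salt displaces at the primary carbon (SN2) without touching either stereocentre.

Step 7
Reactants: 10 tert-butyl{[(2S,3S)-2-ethenyl-4-iodo-2,3-dimethylbutyl]oxy}dimethylsilane; 11 2,2,6-trimethyl-4H-1,3-dioxin-4-one
Product: 13 6-[(3R,4S)-4-({[tert-butyl(dimethyl)silyl]oxy}methyl)-3,4-dimethylhex-5-en-1-yl]-2,2-dimethyl-4H-1,3-dioxin-4-one, via lithium dienolate 12 (not isolated)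
Conditions: LiN(i-Pr)2, THF, −78 °C; then 10, HMPA, −78 → −20 °C
Reagents that add atoms: none
Why: γ-Alkylation of the extended (vinylogous) lithium enolate of the dioxinone by a primary iodide is an SN2 reaction at the methyl terminus, with HMPA raising the nucleophilicity of the dienolate used in excess; this joins C2 to C3.

Step 8
Reactants: 13 6-[(3R,4S)-4-({[tert-butyl(dimethyl)silyl]oxy}methyl)-3,4-dimethylhex-5-en-1-yl]-2,2-dimethyl-4H-1,3-dioxin-4-one
Product: 16 methyl 3-[(1S,2R,3R)-2-({[tert-butyl(dimethyl)silyl]oxy}methyl)-2,3-dimethyl-6-oxocyclohexyl]propanoate, via photoadduct 14 (not isolated), via cyclobutanol ester 15 (not isolated)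
Conditions: hν (medium-pressure Hg lamp, Pyrex filter), MeCN/acetone 9:1, 0 °C; evaporate; then K2CO3, MeOH, 0 °C
Reagents that add atoms: methanol, CO
Why: This is the de Mayo sequence in its dioxinone form (intramolecular enone–alkene [2+2] photocycloaddition, then retro-aldol fragmentation): the excited dioxinone bonds through C1 to the internal vinyl carbon C6 and the 1,4-biradical collapses by C9–C8 coupling to photoadduct 14. The cyclohexane closes in a 6-exo-trig sense (C1 onto C6=C8) and the cyclobutane by radical recombination, which can only give the cis ring fusion. Methoxide then opens the lactone, acetone leaves, and the alkoxide of 15 cleaves C1–C9 in a strain-driven retro-aldol reaction to the C1 ketone and the C8–C10 ester chain. C6, the one stereocentre that remains, is set when C1–C6 forms: the tether folds as a chair with the C4 and C5 methyl groups equatorial and CH2OTBS axial, and C8 turns anti to that axial group, since the other vinyl rotamer eclipses it and the flipped chair would put C8 syn-axial to the C4 methyl. The step needs straight rather than crossed regiochemistry, secured by the four-atom tether (six- over seven-membered closure), and an untouched C6–H next to the new ketone, secured by brief K2CO3/MeOH at 0 °C in a cleavage that never involves C6.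

Step 9
Reactants: 16 methyl 3-[(1S,2R,3R)-2-({[tert-butyl(dimethyl)silyl]oxy}methyl)-2,3-dimethyl-6-oxocyclohexyl]propanoate
Product: 17 methyl 3-[(1S,2R,3R)-2-({[tert-butyl(dimethyl)silyl]oxy}methyl)-6-(dibromomethylidene)-2,3-dimethylcyclohexyl]propanoate
Conditions: CBr4, PPh3, toluene, 80 °C
Reagents that add atoms: carbon tetrabromide, BrC(Br)(Br)Br
Why: Dibromo-olefination by Ph3P=CBr2 (Wittig reaction, first half of the Corey–Fuchs sequence) uses a small, non-basic ylide that should reach the hindered ketone without enolising C6, introduces C11 and spares the ester; once C1 is olefinic, C6 can no longer epimerise.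

Step 10
Reactants: 17 methyl 3-[(1S,2R,3R)-2-({[tert-butyl(dimethyl)silyl]oxy}methyl)-6-(dibromomethylidene)-2,3-dimethylcyclohexyl]propanoate
Product: 19 methyl 3-[(1R,2R,3R)-2-({[tert-butyl(dimethyl)silyl]oxy}methyl)-2,3-dimethyl-6-(propan-2-ylidene)cyclohexyl]propanoate, via alkenylcuprate 18 (not isolated)
Conditions: Me2CuLi (from MeLi and CuI, 5 equiv), Et2O, −78 → 0 °C; then MeI, 0 °C
Reagents that add atoms: lithium dimethylcuprate, [Li+].C[Cu-]C; iodomethane, CI
Why: Double methylation of a gem-dibromoalkene with a Gilman reagent: cross-coupling replaces one bromine, bromine–copper exchange at the other gives alkenylcuprate 18, and MeI alkylates it, while the cuprate does not add to the ester at or below 0 °C.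

Step 11
Reactants: 19 methyl 3-[(1R,2R,3R)-2-({[tert-butyl(dimethyl)silyl]oxy}methyl)-2,3-dimethyl-6-(propan-2-ylidene)cyclohexyl]propanoate
Product: 20 methyl 3-[(1R,2R,3R)-2-(hydroxymethyl)-2,3-dimethyl-6-(propan-2-ylidene)cyclohexyl]propanoate
Conditions: Bu4NF, THF, rt → 45 °C
Reagents that add atoms: none
Why: Fluoride-driven desilylation frees the neopentyl alcohol; the ester and the tetrasubstituted alkene are inert, and lactonisation would need a seven-membered ring.

Step 12
Reactants: 20 methyl 3-[(1R,2R,3R)-2-(hydroxymethyl)-2,3-dimethyl-6-(propan-2-ylidene)cyclohexyl]propanoate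
Product: 21 methyl 3-[(1R,2R,3R)-2-formyl-2,3-dimethyl-6-(propan-2-ylidene)cyclohexyl]propanoate
Conditions: Dess–Martin periodinane, CH2Cl2, rt
Reagents that add atoms: none
Why: Dess–Martin oxidation takes the primary alcohol to the aldehyde under near-neutral conditions, and the product, having no α-hydrogen, can neither enolise nor epimerise.

Step 13
Reactants: 21 methyl 3-[(1R,2R,3R)-2-formyl-2,3-dimethyl-6-(propan-2-ylidene)cyclohexyl]propanoate; 22 indole
Product: 24 methyl 3-[(1R,2R,3R)-2-[hydroxy(1H-indol-3-yl)methyl]-2,3-dimethyl-6-(propan-2-ylidene)cyclohexyl]propanoate (both carbinol epimers), via indolylmagnesium bromide 23 (not isolated)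
Conditions: EtMgBr (slightly less than 1 equiv per indole), Et2O/CH2Cl2, 0 °C; then 21, 0 °C → rt; H2O quench
Reagents that add atoms: none
Why: Grignard-type addition of N-magnesioindole, which reacts with aldehydes through C3 and is too weak a nucleophile to attack the methyl ester; the new carbinol centre forms as a mixture and is removed in step 14.

Step 14
Reactants: 24 methyl 3-[(1R,2R,3R)-2-[hydroxy(1H-indol-3-yl)methyl]-2,3-dimethyl-6-(propan-2-ylidene)cyclohexyl]propanoate
Product: 26 suaveolindole (3-[(1S,2R,3R)-2-(1H-indol-3-ylmethyl)-2,3-dimethyl-6-(propan-2-ylidene)cyclohexyl]propanoic acid), via lithium carboxylate 25 (not isolated)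
Conditions: LiOH, THF/MeOH/H2O, rt; then NaBH4, 65 °C; dilute HCl to pH 4
Reagents that add atoms: lithium hydroxide, [Li+].[OH-]
Why: Saponification followed by reductive deoxygenation in one flask: in base the 3-indolylcarbinol loses hydroxide from the N-deprotonated indole to give a 3-alkylidene-3H-indole, which NaBH4 reduces at the exocyclic carbon, and the carboxylate formed first is inert to borohydride.

Compound list
1 | 1-{[tert-butyl(dimethyl)silyl]oxy}propan-2-one (commercial; also one step from hydroxyacetone) | CC(=O)CO[Si](C)(C)C(C)(C)C | starting material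
2 | triethyl phosphonoacetate | CCOC(=O)CP(=O)(OCC)OCC | starting material
3 | ethyl (2E)-4-{[tert-butyl(dimethyl)silyl]oxy}-3-methylbut-2-enoate | CCOC(=O)/C=C(\C)CO[Si](C)(C)C(C)(C)C | intermediate
4 | (2E)-4-{[tert-butyl(dimethyl)silyl]oxy}-3-methylbut-2-en-1-ol | OC/C=C(\C)CO[Si](C)(C)C(C)(C)C | intermediate
5 | propanoyl chloride | CCC(=O)Cl | starting material
6 | (2E)-4-{[tert-butyl(dimethyl)silyl]oxy}-3-methylbut-2-en-1-yl propanoate | CCC(=O)OC/C=C(\C)CO[Si](C)(C)C(C)(C)C | intermediate
7 | E(O)-boron enolate of 6 (methyl trans to O–B; boron held in the (4R,5R)-1,3-bis(arylsulfonyl)-4,5-diphenyl-1,3,2-diazaborolidine) | C/C=C(/OB1N(S(=O)(=O)c2cc(C(F)(F)F)cc(C(F)(F)F)c2)[C@H](c2ccccc2)[C@@H](c2ccccc2)N1S(=O)(=O)c1cc(C(F)(F)F)cc(C(F)(F)F)c1)OC/C=C(\C)CO[Si](C)(C)C(C)(C)C | intermediate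
8 | (2S,3S)-3-({[tert-butyl(dimethyl)silyl]oxy}methyl)-2,3-dimethylpent-4-enoic acid | OC(=O)[C@@H](C)[C@@](C)(CO[Si](C)(C)C(C)(C)C)C=C | intermediate
9 | (2S,3S)-3-({[tert-butyl(dimethyl)silyl]oxy}methyl)-2,3-dimethylpent-4-en-1-ol | OC[C@@H](C)[C@@](C)(CO[Si](C)(C)C(C)(C)C)C=C | intermediate
10 | tert-butyl{[(2S,3S)-2-ethenyl-4-iodo-2,3-dimethylbutyl]oxy}dimethylsilane | IC[C@@H](C)[C@@](C)(CO[Si](C)(C)C(C)(C)C)C=C | intermediate
11 | 2,2,6-trimethyl-4H-1,3-dioxin-4-one | CC1=CC(=O)OC(C)(C)O1 | starting material
12 | lithium dienolate of 11 (2,2-dimethyl-6-methylidene-6H-1,3-dioxin-4-olate) | [Li+].C=C1C=C([O-])OC(C)(C)O1 | intermediate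
13 | 6-[(3R,4S)-4-({[tert-butyl(dimethyl)silyl]oxy}methyl)-3,4-dimethylhex-5-en-1-yl]-2,2-dimethyl-4H-1,3-dioxin-4-one | CC1(C)OC(=O)C=C(CC[C@@H](C)[C@@](C)(CO[Si](C)(C)C(C)(C)C)C=C)O1 | intermediate
14 | tricyclic photoadduct: cyclohexane C1–C6 cis-fused at C1–C6 to the cyclobutane (C1, C6, C8, C9), itself cis-fused at C1–C9 to the 2,2-dimethyl-1,3-dioxan-4-one; C8 and C9 anti to CH2OTBS, the C1–O bond syn to it | O=C1OC(C)(C)O[C@@]23CC[C@@H](C)[C@@](C)(CO[Si](C)(C)C(C)(C)C)[C@@H]2C[C@@H]13 | intermediate
15 | methyl 1-hydroxy-5-({[tert-butyl(dimethyl)silyl]oxy}methyl)-4,5-dimethylbicyclo[4.2.0]octane-8-carboxylate (cis-fused, configuration as in 14; present as its potassium alkoxide) | O[C@@]12CC[C@@H](C)[C@@](C)(CO[Si](C)(C)C(C)(C)C)[C@@H]1C[C@H]2C(=O)OC | intermediate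
16 | methyl 3-[(1S,2R,3R)-2-({[tert-butyl(dimethyl)silyl]oxy}methyl)-2,3-dimethyl-6-oxocyclohexyl]propanoate | O=C1CC[C@@H](C)[C@@](C)(CO[Si](C)(C)C(C)(C)C)[C@@H]1CCC(=O)OC | intermediate
17 | methyl 3-[(1S,2R,3R)-2-({[tert-butyl(dimethyl)silyl]oxy}methyl)-6-(dibromomethylidene)-2,3-dimethylcyclohexyl]propanoate | BrC(Br)=C1CC[C@@H](C)[C@@](C)(CO[Si](C)(C)C(C)(C)C)[C@@H]1CCC(=O)OC | intermediate
18 | lithium methyl(1-methylalkenyl)cuprate derived from 17 (C11 carries CH3 and Cu; either alkene geometry) | [Li+].C[Cu-]C(C)=C1CC[C@@H](C)[C@@](C)(CO[Si](C)(C)C(C)(C)C)[C@@H]1CCC(=O)OC | intermediate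
19 | methyl 3-[(1R,2R,3R)-2-({[tert-butyl(dimethyl)silyl]oxy}methyl)-2,3-dimethyl-6-(propan-2-ylidene)cyclohexyl]propanoate | CC(C)=C1CC[C@@H](C)[C@@](C)(CO[Si](C)(C)C(C)(C)C)[C@@H]1CCC(=O)OC | intermediate
20 | methyl 3-[(1R,2R,3R)-2-(hydroxymethyl)-2,3-dimethyl-6-(propan-2-ylidene)cyclohexyl]propanoate | CC(C)=C1CC[C@@H](C)[C@@](C)(CO)[C@@H]1CCC(=O)OC | intermediate
21 | methyl 3-[(1R,2R,3R)-2-formyl-2,3-dimethyl-6-(propan-2-ylidene)cyclohexyl]propanoate | CC(C)=C1CC[C@@H](C)[C@@](C)(C=O)[C@@H]1CCC(=O)OC | intermediate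
22 | indole | c1ccc2[nH]ccc2c1 | starting material
23 | indol-1-ylmagnesium bromide | Br[Mg]n1ccc2ccccc12 | intermediate
24 | methyl 3-[(1R,2R,3R)-2-[hydroxy(1H-indol-3-yl)methyl]-2,3-dimethyl-6-(propan-2-ylidene)cyclohexyl]propanoate (both carbinol epimers) | CC(C)=C1CC[C@@H](C)[C@@](C)(C(O)c2c[nH]c3ccccc23)[C@@H]1CCC(=O)OC | intermediate
25 | lithium 3-[(1R,2R,3R)-2-[hydroxy(1H-indol-3-yl)methyl]-2,3-dimethyl-6-(propan-2-ylidene)cyclohexyl]propanoate | [Li+].CC(C)=C1CC[C@@H](C)[C@@](C)(C(O)c2c[nH]c3ccccc23)[C@@H]1CCC(=O)[O-] | intermediate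
26 | suaveolindole, 3-[(1S,2R,3R)-2-(1H-indol-3-ylmethyl)-2,3-dimethyl-6-(propan-2-ylidene)cyclohexyl]propanoic acid | CC(C)=C1CC[C@@H](C)[C@@](C)(Cc2c[nH]c3ccccc23)[C@@H]1CCC(=O)O | target

Total step count: 14. Longest linear sequence: 14 steps (1 → 26).

Steps most likely to fail

Step 8. The ring closure may show poor facial selectivity (C8 adding syn to CH2OTBS), may turn to crossed regiochemistry, or C6 may epimerise during the basic cleavage. The fallback sets out from 13 and comes back at 16, building the ring by metathesis and attaching the chain by enolate chemistry. Heating 13 in wet toluene at 110 °C opens the dioxinone to the acylketene, whose hydration and decarboxylation should give methyl ketone F1. Kinetic enolisation (LiN(i-Pr)2, THF, −78 °C) with Et3SiCl trapping gives the terminal silyl enol ether F2. Ring-closing metathesis of the enol ether with the vinyl group (second-generation Grubbs catalyst, toluene, 80 °C) expels ethene and gives cyclic silyl enol ether F3, in which C1(OSi)=C6 is a regiodefined enolate equivalent. Mukaiyama–Michael addition to methyl acrylate (TiCl4, CH2Cl2, −78 °C) then puts C8–C10 on C6 anti to the pseudoaxial CH2OTBS group and returns 16.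

Step 7. Displacement at the β-branched iodide may be so slow that the dienolate decomposes or alkylates at its α-carbon. The fallback sets out from 10 and comes back at 13. The iodide alkylates the far more nucleophilic dianion of tert-butyl acetoacetate (2 equiv LiN(i-Pr)2, THF, 0 °C) at its terminal carbon to give tert-butyl β-keto ester F4. Acetone with (CF3CO)2O and CF3CO2H at 0 °C then converts the tert-butyl β-keto ester directly into dioxinone 13.

Step 9. Addition of the ylide to the hindered α-branched ketone may be sluggish, and prolonged heating with phosphonium bromides may enolise C6 or strip the silyl ether. The fallback sets out from 16 and comes back at 19, bypassing 17 and step 10. Aldol addition of the lithium enolate of phenyl 2-methylpropanoate (THF, −78 → 0 °C) to the C1 ketone, with spontaneous lactonisation by loss of phenoxide, gives spiro β-lactone F5. Thermal decarboxylation (toluene, 110–140 °C) extrudes CO2 stereospecifically to leave the isopropylidene group of 19.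

Further compounds
F1 | step 8 | (5R,6S)-6-({[tert-butyl(dimethyl)silyl]oxy}methyl)-5,6-dimethyloct-7-en-2-one | CC(=O)CC[C@@H](C)[C@@](C)(CO[Si](C)(C)C(C)(C)C)C=C
F2 | step 8 | {[(5R,6S)-6-({[tert-butyl(dimethyl)silyl]oxy}methyl)-5,6-dimethylocta-1,7-dien-2-yl]oxy}(triethyl)silane | C=C(O[Si](CC)(CC)CC)CC[C@@H](C)[C@@](C)(CO[Si](C)(C)C(C)(C)C)C=C
F3 | step 8 | tert-butyl(dimethyl){[(1R,6R)-1,6-dimethyl-3-[(triethylsilyl)oxy]cyclohex-2-en-1-yl]methoxy}silane | CC[Si](CC)(CC)OC1=C[C@](C)(CO[Si](C)(C)C(C)(C)C)[C@H](C)CC1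
F4 | step 7 | tert-butyl (6R,7S)-7-({[tert-butyl(dimethyl)silyl]oxy}methyl)-6,7-dimethyl-3-oxonon-8-enoate | CC(C)(C)OC(=O)CC(=O)CC[C@@H](C)[C@@](C)(CO[Si](C)(C)C(C)(C)C)C=C
F5 | step 9 | spiro β-lactone of 16: 3,3-dimethyl-2-oxo-1-oxaspiro[3.5]nonane spiro-fused at C1 of the ring, ring stereocentres as in 16, both spiro epimers | CC1(C)C(=O)OC12CC[C@@H](C)[C@@](C)(CO[Si](C)(C)C(C)(C)C)[C@@H]2CCC(=O)OC
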